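**Retrosynthetic overview**

1. The target is read as 19-tigloyloxy-labda-7,13(Z)-dien-15-oic acid (labdane numbering; 4β-CH2O, 4α-CH3, 5α-H, 9α-H, 10β-CH3).
2. Side chain: the acid is unmasked last; the C12–C13 bond comes from a B-alkyl Suzuki–Miyaura coupling of a C9 vinyl group with a (Z)-3-iodobut-2-enoate; the tiglate is put on C19–OH.
3. C9 (H α, vinyl β) comes from the C9 ketone by vinyl addition and palladium–formate hydrogenolysis; C4 is set by α-face methylation of the C19 ester enolate.
4. Ring order: ring B is bought as (R)-carvone (C5 stereocentre); ring A is closed onto it by stitching ethylene (C1–C2) between C10 and C3 in a radical annulation.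
5. Enabling feature: C10 is the α'-carbon of the ring B ketone (C9) and C3 is the CH2 terminus of an acrylate on C4; the two are 1,4-related through C5–C4 and cannot close on each other, but a two-carbon unit completes the six-membered ring A.

Key step: step 5

Remark: compounds 3–8 are carried as epimer mixtures at C10 and compounds 10–13 as epimer mixtures at C4, because both centres are made planar again later (C10 radical in step 5, C4 enolate in step 8).

**Step 1**
Reactants: 1 (R)-(−)-carvone
Product: 3 6-methylcarvone (C10 epimers), via lithium enolate 2 (not isolated)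
Conditions: LDA, THF, −78 °C; MeI, −78 → 0 °C
Reagents that add atoms: iodomethane, CI
Why: Kinetic α'-deprotonation of the enone and C-methylation of the enolate (enolate alkylation) should install the future C20 methyl group; the new centre is planarised again in steps 4 and 5.

**Step 2**
Reactants: 3 6-methylcarvone
Product: 4 allylic alcohol
Conditions: SeO2 (cat.), t-BuOOH, CH2Cl2, rt
Reagents that add atoms: tert-butyl hydroperoxide, CC(C)(C)OO
Why: Riley-type allylic oxidation (ene reaction, then 2,3-sigmatropic shift) should attack only the electron-rich 1,1-disubstituted alkene and prefer its methyl group over the ring methine; no stereocentre is formed.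

**Step 3**
Reactants: 4 allylic alcohol
Product: 6 methyl acrylate, via enal 5 (not isolated)
Conditions: MnO2, 1,4-dimethyl-1,2,4-triazolium iodide (cat.), DBU, MeOH, CH2Cl2, rt
Reagents that add atoms: methanol, CO
Why: Tandem MnO2 oxidation and N-heterocyclic-carbene-catalysed oxidative esterification should take the allylic alcohol through the enal and its acyl azolium to the methyl ester without cyanide or strong acid, which the enone would not tolerate.

**Step 4**
Reactants: 6 methyl acrylate
Product: 8 tertiary α-bromo ketone, via lithium enolate 7 (not isolated)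
Conditions: LDA, THF, −78 °C; Br2 (CH2Cl2 solution), −78 °C; cold work-up, used at once
Reagents that add atoms: bromine, BrBr
Why: Kinetic enolate formation at the only α'-hydrogen (C10) and electrophilic bromination of the enolate should give the radical precursor; its C10 configuration is of no consequence.

**Step 5**
Reactants: 8 tertiary α-bromo ketone; 9 ethylene
Product: 10 bicyclic enone ester (trans-decalin, C4 epimers)
Conditions: (Me3Si)3SiH (slow addition), AIBN (cat.), ethylene (15 bar), benzene, 80 °C
Reagents that add atoms: none
Why: Proposed new method: bromine abstraction from 8 by the silyl radical gives the tertiary α-keto radical at C10, this electrophilic radical adds to ethylene (C1–C10 bond), the nucleophilic primary radical formed at C2 closes onto the CH2 terminus C3 of the acrylate (C2–C3 bond), and the α-ester radical at C4 takes hydrogen from the silane to carry the chain; direct closure of C10 onto C3 would give a cyclobutane, so the radical waits for ethylene. The closest known reaction type is the tin- or silane-mediated radical annulation, in which an α-carbonyl radical adds to an alkene and the adduct radical cyclises onto a tethered acceptor; what is new is ethylene as the two-carbon partner with a tertiary α-keto radical and a 6-endo closure in one chain. Ring A is closed in the 6-endo-trig mode, the normal regiochemistry for an alkyl radical attacking an acrylate that is tethered through its α-carbon. C10 is controlled by the C5 stereocentre bought with carvone: ethylene should add to the planar radical on the face opposite the C5 substituent, so C1 and C4 become trans on ring B and the ring fusion is trans (10β-CH3, 5α-H), while C4 is formed without control and is corrected in step 8. The step needs chemoselectivity of the C2 radical for the acrylate over the ring B enone and over a second ethylene, and this is secured by the unhindered ester-activated CH2 terminus held within reach on the equatorial C5 substituent, whereas attack on the ring-substituted enone carbon C7 would need a boat-like bicyclo[2.2.2]octane transition state. Premature reduction of the C10 radical only returns ketone 6, which can be brominated again.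

**Step 6**
Reactants: 10 bicyclic enone ester
Product: 12 tertiary allylic methyl carbonate (9α-vinyl, 9β-OCO2CH3), via cerium alkoxide 11 (not isolated)
Conditions: CH2=CHMgBr, CeCl3, THF, −78 °C; then ClCO2Me, −78 → 0 °C
Reagents that add atoms: vinylmagnesium bromide, C=C[Mg]Br; methyl chloroformate, COC(Cl)=O
Why: 1,2-Addition of the organocerium reagent to the hindered enone carbonyl should occur from the α face, anti to the axial 10-methyl group, without touching the ester, and the alkoxide is O-acylated in the same flask.

**Step 7**
Reactants: 12 tertiary allylic methyl carbonate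
Product: 13 9β-vinyl-9α-H ester (C4 epimers)
Conditions: Pd(OAc)2 (cat.), n-Bu3P, HCO2H, Et3N, THF, 40 °C
Reagents that add atoms: none
Why: In this palladium-catalysed formate hydrogenolysis of an allylic carbonate (Tsuji–Trost-type reduction), zerovalent palladium should ionise the carbonate anti to the β-oxygen and deliver hydride to the most substituted allyl terminus C9 on the α face, which gives 9α-H with the vinyl group β and leaves C7=C8 in place.

**Step 8**
Reactants: 13 9β-vinyl-9α-H ester
Product: 15 4α-methyl-4β-ester, via lithium ester enolate 14 (not isolated)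
Conditions: LDA, THF, −78 → 0 °C; MeI, DMPU, −78 °C → rt
Reagents that add atoms: iodomethane, CI
Why: In this ester enolate alkylation, iodomethane should approach the exocyclic enolate from the equatorial α face, away from the axial 10-methyl group, so the ester carbon stays axial (4β) and both C4 epimers of 13 converge on one quaternary centre.

**Step 9**
Reactants: 15 4α-methyl-4β-ester
Product: 16 C19 primary alcohol
Conditions: LiAlH4, THF, 0 °C → reflux
Reagents that add atoms: none
Why: Hydride reduction of the hindered axial ester (LiAlH4 reduction) should give the neopentyl alcohol while the isolated alkenes stay inert.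

**Step 10**
Reactants: 16 C19 primary alcohol
Product: 17 C19 tiglate
Conditions: tigloyl chloride, pyridine, DMAP (cat.), CH2Cl2, 0 °C → rt
Reagents that add atoms: tigloyl chloride, C/C=C(\C)C(Cl)=O
Why: DMAP-catalysed acylation of the primary alcohol with the acid chloride should give the ester; pyridine is used instead of a trialkylamine to avoid ketene formation and loss of the E geometry.

**Step 11**
Reactants: 18 2-butynoic acid
Product: 19 (Z)-3-iodobut-2-enoic acid
Conditions: NaI, AcOH, 110 °C
Reagents that add atoms: sodium iodide, [Na+].[I-]
Why: Anti hydroiodination of the alkynoic acid (conjugate addition of iodide, then protonation) should give the Z vinyl iodide with iodine cis to the carboxyl group.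

**Step 12**
Reactants: 19 (Z)-3-iodobut-2-enoic acid
Product: 20 2-(trimethylsilyl)ethyl (Z)-3-iodobut-2-enoate
Conditions: Me3SiCH2CH2OH, DCC, DMAP (cat.), CH2Cl2, 0 °C → rt
Reagents that add atoms: 2-(trimethylsilyl)ethanol, C[Si](C)(C)CCO
Why: Steglich esterification should mask the acid as a fluoride-labile ester without touching the vinyl iodide geometry.

**Step 13**
Reactants: 17 C19 tiglate; 20 2-(trimethylsilyl)ethyl (Z)-3-iodobut-2-enoate
Product: 22 silyl-ethyl ester of the target, via alkylborane 21 (not isolated)
Conditions: 9-BBN-H, THF, rt; then 20, Pd(dppf)Cl2 (cat.), AsPh3, Cs2CO3, DMF/H2O, rt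
Reagents that add atoms: none
Why: Brown hydroboration should place boron on the terminal carbon of the only monosubstituted alkene, and the B-alkyl Suzuki–Miyaura coupling joins C12 to C13 with retention of the Z geometry of the vinyl iodide.

**Step 14**
Reactants: 22 silyl-ethyl ester of the target
Product: 23 CNP0249147.2 (target)
Conditions: Bu4NF, THF, rt; then dilute aq. HCl, 0 °C
Reagents that add atoms: none
Why: Fluoride-induced β-elimination of the 2-(trimethylsilyl)ethyl ester should free the acid under conditions that leave the tiglate, the Z-enoate and the ring alkene untouched.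

**Compound list**

1 | (R)-(−)-carvone, (5R)-2-methyl-5-(prop-1-en-2-yl)cyclohex-2-en-1-one | C=C(C)[C@@H]1CC=C(C)C(=O)C1 | starting material
2 | lithium cross-conjugated dienolate of 1 (O–Li on C9, C9=C10) | C=C(C)[C@@H]1CC=C(C)C(O[Li])=C1 | intermediate
3 | 6-methylcarvone, (5R)-2,6-dimethyl-5-(prop-1-en-2-yl)cyclohex-2-en-1-one, epimers at the methyl-bearing carbon C10 | C=C(C)[C@@H]1CC=C(C)C(=O)C1C | intermediate
4 | (5R)-5-(3-hydroxyprop-1-en-2-yl)-2,6-dimethylcyclohex-2-en-1-one (C10 epimers) | C=C(CO)[C@@H]1CC=C(C)C(=O)C1C | intermediate
5 | 2-[(1R)-2,4-dimethyl-3-oxocyclohex-4-en-1-yl]prop-2-enal (C10 epimers) | C=C(C=O)[C@@H]1CC=C(C)C(=O)C1C | intermediate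
6 | methyl 2-[(1R)-2,4-dimethyl-3-oxocyclohex-4-en-1-yl]prop-2-enoate (C10 epimers) | C=C(C(=O)OC)[C@@H]1CC=C(C)C(=O)C1C | intermediate
7 | lithium enolate of 6 (O–Li on C9, C9=C10) | C=C(C(=O)OC)[C@@H]1CC=C(C)C(O[Li])=C1C | intermediate
8 | methyl 2-(2-bromo-2,4-dimethyl-3-oxocyclohex-4-en-1-yl)prop-2-enoate, ring carbon 1 with the C5 configuration of (R)-carvone, either epimer at the bromine-bearing carbon | C=C(C(=O)OC)[C@@H]1CC=C(C)C(=O)C1(C)Br | intermediate
9 | ethylene | C=C | starting material
10 | methyl 4a,6-dimethyl-5-oxo-1,2,3,4,4a,5,8,8a-octahydronaphthalene-1-carboxylate, trans-fused (10β-CH3, 5α-H), C4 epimers | COC(=O)C1CCC[C@]2(C)C(=O)C(C)=CC[C@@H]12 | intermediate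
11 | dichlorocerium alkoxide of the 9β-hydroxy-9α-vinyl adduct of 10 | COC(=O)C1CCC[C@]2(C)[C@](O[Ce](Cl)Cl)(C=C)C(C)=CC[C@@H]12 | intermediate
12 | methyl 5-(methoxycarbonyloxy)-4a,6-dimethyl-5-vinyl-1,2,3,4,4a,5,8,8a-octahydronaphthalene-1-carboxylate (9β-OCO2CH3, 9α-vinyl, C4 epimers) | COC(=O)C1CCC[C@]2(C)[C@](OC(=O)OC)(C=C)C(C)=CC[C@@H]12 | intermediate
13 | methyl 4a,6-dimethyl-5-vinyl-1,2,3,4,4a,5,8,8a-octahydronaphthalene-1-carboxylate (9β-vinyl, 9α-H, 10β-CH3, 5α-H, C4 epimers) | COC(=O)C1CCC[C@]2(C)[C@@H](C=C)C(C)=CC[C@@H]12 | intermediate
14 | lithium ester enolate of 13 (exocyclic at C4) | COC(O[Li])=C1CCC[C@]2(C)[C@@H](C=C)C(C)=CC[C@@H]12 | intermediate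
15 | methyl 1,4a,6-trimethyl-5-vinyl-1,2,3,4,4a,5,8,8a-octahydronaphthalene-1-carboxylate (4β-CO2CH3, 4α-CH3, 9β-vinyl) | COC(=O)[C@@]1(C)CCC[C@]2(C)[C@@H](C=C)C(C)=CC[C@@H]12 | intermediate
16 | the corresponding C19 alcohol (4β-CH2OH, 4α-CH3, 9β-vinyl) | OC[C@@]1(C)CCC[C@]2(C)[C@@H](C=C)C(C)=CC[C@@H]12 | intermediate
17 | (E)-2-methylbut-2-enoate (tiglate) of 16 | C/C=C(\C)C(=O)OC[C@@]1(C)CCC[C@]2(C)[C@@H](C=C)C(C)=CC[C@@H]12 | intermediate
18 | 2-butynoic acid | CC#CC(=O)O | starting material
19 | (Z)-3-iodobut-2-enoic acid | I/C(C)=C\C(=O)O | intermediate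
20 | 2-(trimethylsilyl)ethyl (Z)-3-iodobut-2-enoate | I/C(C)=C\C(=O)OCC[Si](C)(C)C | intermediate
21 | B-alkyl-9-borabicyclo[3.3.1]nonane from 17 (boron on C12) | C/C=C(\C)C(=O)OC[C@@]1(C)CCC[C@]2(C)[C@@H](CCB3C4CCCC3CCC4)C(C)=CC[C@@H]12 | intermediate
22 | 2-(trimethylsilyl)ethyl 19-tigloyloxy-labda-7,13(Z)-dien-15-oate | C/C=C(\C)C(=O)OC[C@@]1(C)CCC[C@]2(C)[C@@H](CC/C(C)=C\C(=O)OCC[Si](C)(C)C)C(C)=CC[C@@H]12 | intermediate
23 | CNP0249147.2, 19-[(E)-2-methylbut-2-enoyloxy]labda-7,13(Z)-dien-15-oic acid | C/C=C(\C)C(=O)OC[C@@]1(C)CCC[C@]2(C)[C@@H](CC/C(C)=C\C(=O)O)C(C)=CC[C@@H]12 | target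

**Step count and risks**

Total step count: 14. Longest linear sequence: 12 (steps 1–10, 13 and 14); steps 11 and 12 make the side-chain fragment.

Steps most likely to fail:

1. Step 5 (Proposed new method). The C10 radical may be reduced by the silane before it captures ethylene, the C2 radical may add a second ethylene or close onto the ring B enone, or ethylene may add with poor facial control. The fallback uses known chemistry, sets out from 6 and comes back at 10, and makes the two bonds one after the other. The lithium enolate 7 of ketone 6 (LDA, THF, −78 °C) is C-alkylated with 2-bromoethyl trifluoromethanesulfonate, anti to the C5 substituent, to give the 2-bromoethyl ketone F1. A tin hydride 6-endo radical cyclisation of F1 onto the acrylate (Bu3SnH, AIBN, benzene, 80 °C, high dilution) then gives 10.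

2. Step 7. Hydride may be transferred to a terminal allyl carbon to give a conjugated diene, β-hydride elimination may give a triene, or facial control at C9 may be eroded; incomplete acylation of the hindered alkoxide in step 6 would also surface here. The fallback sets out from 10 and comes back at 13. Wittig methylenation of the C9 ketone (Ph3P=CH2, toluene, 80 °C) gives the exocyclic diene F2. Hydroboration of its 1,1-disubstituted alkene from the α face (9-BBN-H, THF; then NaOH, H2O2) gives the 9β-hydroxymethyl compound F3. Dess–Martin oxidation gives the aldehyde F4, and a second Wittig methylenation (Ph3P=CH2, THF, −78 → 0 °C) gives 13.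

3. Step 2. Oxidation may compete at the ring methine C5 or at C10, or run on past the alcohol, so that conversion to the allylic alcohol is low. The fallback sets out from 3 and comes back at 5. Ene-type allylic chlorination of the isopropenyl group (Ca(OCl)2, CO2, CH2Cl2/H2O, 0 °C) gives the allylic chloride F5. Kornblum-type oxidation with trimethylamine N-oxide (DMSO, rt) gives enal 5, which is then esterified under the conditions of step 3.

**Further compounds**

F1 | step 5 | methyl 2-[2-(2-bromoethyl)-2,4-dimethyl-3-oxocyclohex-4-en-1-yl]prop-2-enoate, bromoethyl group trans to the acrylate substituent | C=C(C(=O)OC)[C@@H]1CC=C(C)C(=O)[C@@]1(C)CCBr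
F2 | step 7 | methyl 4a,6-dimethyl-5-methylidene-1,2,3,4,4a,5,8,8a-octahydronaphthalene-1-carboxylate (trans-fused, C4 epimers) | COC(=O)C1CCC[C@]2(C)C(=C)C(C)=CC[C@@H]12
F3 | step 7 | methyl 5-(hydroxymethyl)-4a,6-dimethyl-1,2,3,4,4a,5,8,8a-octahydronaphthalene-1-carboxylate (9β-CH2OH, 9α-H, C4 epimers) | COC(=O)C1CCC[C@]2(C)[C@@H](CO)C(C)=CC[C@@H]12
F4 | step 7 | methyl 5-formyl-4a,6-dimethyl-1,2,3,4,4a,5,8,8a-octahydronaphthalene-1-carboxylate (9β-CHO, 9α-H, C4 epimers) | COC(=O)C1CCC[C@]2(C)[C@@H](C=O)C(C)=CC[C@@H]12
F5 | step 2 | (5R)-5-(3-chloroprop-1-en-2-yl)-2,6-dimethylcyclohex-2-en-1-one (C10 epimers) | C=C(CCl)[C@@H]1CC=C(C)C(=O)C1C
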